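**Plan**

- Target read as (2S,3R,3aR,5R)-5-methoxy-2-methyl-3a-allyl-3-(3,4,5-trimethoxyphenyl)-3,3a,4,5-tetrahydro-1-benzofuran-6(2H)-one: 2-Me/3-Ar trans, 3-Ar/3a-allyl cis, 5-OMe trans to 3a-allyl. Enabling feature: the carbocycle is a cyclic vinylogous ester, O1–C7a=C7–C6(=O), so C7a is a lactone carbonyl in disguise. C4 (at the formyl level) on quaternary C3a plus C7a form a 1,3-dielectrophile, and C5(OMe)–C6(=O)–C7 is methoxyacetone, a 1,3-dinucleophile.
- Retrosynthetic cuts, in order: (a) the C4–H/C5–H pair, back to the cross-conjugated dienone with C4=C5; (b) C4–C5 and C7=C7a together, freeing methoxyacetone from a γ-lactone that carries a dimethoxymethyl group (C4) on C3a; (c) C3a–C4, C3a–allyl and C3–aryl, back to (S)-5-methylbutenolide and (S)-γ-valerolactone.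
- Forward: the five-membered O-ring is made first, as the lactone, and decorated. The six-membered carbocycle is then annulated onto it in one pot, and one conjugate reduction finishes.
- Stereochemistry: C2 is bought. C3 is set anti to the C2 methyl (cuprate addition). C3a is set by the order of two enolate alkylations, each anti to the C3 aryl (allyl first, C4 last). C5 is set by equilibration α to C6=O, relayed from C3a.

Key step: step 6

Remark: C5 lies α to the C6 ketone and is epimerisable; the (5R) epimer (OMe pseudo-equatorial, trans to the pseudo-axial 3a-allyl group) is assumed to be the more stable one, so C5 is left to equilibration.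

Step 1
Reactants: 1 (5S)-5-methyldihydrofuran-2(3H)-one [(S)-γ-valerolactone]
Product: 3 (5S)-5-methylfuran-2(5H)-one, via selanyl lactone 2 (not isolated)
Conditions: LiN(iPr)2 (LDA, 1.1 equiv), THF, −78 °C; PhSeBr; then 30% aq. H2O2, CH2Cl2, 0 °C → rt
Reagents that add atoms: none
Why: Reich–Grieco dehydrogenation, in which the lactone enolate is selenenylated at C3 and the selenoxide undergoes syn-elimination towards C4 (the only β-hydrogens), should give the conjugated butenolide without touching the C5 stereocentre.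

Step 2
Reactants: 3 (5S)-5-methylfuran-2(5H)-one; 4 (3,4,5-trimethoxyphenyl)magnesium bromide (commercial THF solution)
Product: 6 (4S,5S)-5-methyl-4-(3,4,5-trimethoxyphenyl)dihydrofuran-2(3H)-one, via silyl ketene acetal 5 (not isolated)
Conditions: CuBr·SMe2 (10 mol%), Me3SiCl (1.5 equiv), THF, −78 °C; then 1 M HCl
Reagents that add atoms: (3,4,5-trimethoxyphenyl)magnesium bromide, COc1cc([Mg]Br)cc(OC)c1OC
Why: In this copper-catalysed, Me3SiCl-accelerated conjugate addition of an aryl Grignard reagent the aryl group should enter the butenolide face anti to the C5 methyl group, giving the 4,5-trans lactone (C3 of the target set from C2).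

Step 3
Reactants: 6 (4S,5S)-5-methyl-4-(3,4,5-trimethoxyphenyl)dihydrofuran-2(3H)-one; 7 allyl bromide
Product: 8 (3R,4S,5S)-5-methyl-3-(prop-2-en-1-yl)-4-(3,4,5-trimethoxyphenyl)dihydrofuran-2(3H)-one
Conditions: LiN(iPr)2 (LDA, 1.1 equiv), THF, −78 °C; allyl bromide, −78 → −30 °C
Reagents that add atoms: allyl bromide, C=CCBr
Why: Alkylation of the lithium lactone enolate with allyl bromide should occur anti to the adjacent C4 aryl group (3,4-trans); the centre is re-made in step 4, so this step only places the allyl group.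

Step 4
Reactants: 8 (3R,4S,5S)-5-methyl-3-(prop-2-en-1-yl)-4-(3,4,5-trimethoxyphenyl)dihydrofuran-2(3H)-one; 9 trimethyl orthoformate
Product: 11 (3S,4R,5S)-3-(dimethoxymethyl)-5-methyl-3-(prop-2-en-1-yl)-4-(3,4,5-trimethoxyphenyl)dihydrofuran-2(3H)-one, via silyl ketene acetal 10 (not isolated)
Conditions: LiN(iPr)2 (LDA, 1.1 equiv), Me3SiCl, THF, −78 °C; solvent change to CH2Cl2; then HC(OMe)3, Me3SiOTf (10 mol%), −78 → −20 °C
Reagents that add atoms: trimethyl orthoformate, COC(OC)OC
Why: In this Mukaiyama-type C-alkylation of the ketene silyl acetal by the dimethoxycarbenium ion the electrophile should again enter anti to the C4 aryl group, so the allyl group is pushed cis to the aryl and the quaternary centre (C3a of the target) is set by the order of the two alkylations.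

Step 5
Reactants: 12 1-methoxypropan-2-one (methoxyacetone)
Product: 13 (Z)-1-methoxy-2-(trimethylsilyloxy)prop-1-ene
Conditions: Me3SiCl, Et3N, DMF, 80 °C
Reagents that add atoms: chlorotrimethylsilane, C[Si](C)(C)Cl
Why: Equilibrating silylation (House conditions) should favour the more substituted enol silane on the methoxy-bearing side, which fixes C5 as the only nucleophilic carbon in the first stage of step 6 (the double-bond geometry is immaterial).

Step 6
Reactants: 11 (3S,4R,5S)-3-(dimethoxymethyl)-5-methyl-3-(prop-2-en-1-yl)-4-(3,4,5-trimethoxyphenyl)dihydrofuran-2(3H)-one; 13 (Z)-1-methoxy-2-(trimethylsilyloxy)prop-1-ene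
Product: 16 (2S,3R,3aS)-5-methoxy-2-methyl-3a-(prop-2-en-1-yl)-3-(3,4,5-trimethoxyphenyl)-3,3a-dihydro-1-benzofuran-6(2H)-one, via methoxy ketone 14 (not isolated), via hydroxy diketone 15 (not isolated)
Conditions: Me3SiOTf (20 mol%), CH2Cl2, −78 °C; then LiN(SiMe3)2 (LiHMDS, 3.5 equiv), THF, −78 → 0 °C; then TsOH·H2O (5 equiv), rt
Reagents that add atoms: (Z)-1-methoxy-2-(trimethylsilyloxy)prop-1-ene, CO/C=C(/C)O[Si](C)(C)C
Why: In the first stage Me3SiOTf ionises the neopentyl acetal of 11 to an oxocarbenium ion at C4, which the enol silane 13 attacks through C5 (C4–C5 bond, silicon leaving as Me3SiOMe) to give 14. In the second stage the kinetic methyl enolate (C7) of 14 adds to the lactone carbonyl C7a and the tetrahedral intermediate opens to the β-diketonate of 15 (C7–C7a bond); acid then recloses O1 onto C7a with loss of water (C7=C7a of the vinylogous ester) and expels the C4 methoxy group β to C6=O to give the cross-conjugated dienone. The closest known reaction types are the Mukaiyama–Noyori addition of enol silanes to acetals, the Dieckmann-type acylation of a ketone enolate by a lactone leading to a cyclohexane-1,3-dione, and the acid-induced loss of methanol from Danishefsky-type β-methoxy ketones. The carbocycle closes by a 6-(enolendo)-exo-trig attack of C7 on C7a, and the five-membered O-ring re-forms by 5-exo-trig addition of the C2 hydroxyl to the C7a ketone followed by dehydration. No lasting stereocentre is created: the C4 and C5 centres of 14 are erased by the elimination, while C2, C3 and the quaternary C3a carry no acidic hydrogen and should be untouched. The selectivity needed is positional (C5 to C4, C7 to C7a): it is secured by the fixed double-bond position in 13, by the inertness of the lactone in the Lewis-acid stage, and by kinetic deprotonation of the unhindered methyl group, while the C4 oxygen, being an ether, blocks retro-aldol cleavage and is lost only after the ring has closed.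

Step 7
Reactants: 16 (2S,3R,3aS)-5-methoxy-2-methyl-3a-(prop-2-en-1-yl)-3-(3,4,5-trimethoxyphenyl)-3,3a-dihydro-1-benzofuran-6(2H)-one
Product: 18 (2S,3R,3aR,5R)-5-methoxy-2-methyl-3a-(prop-2-en-1-yl)-3-(3,4,5-trimethoxyphenyl)-3,3a,4,5-tetrahydro-1-benzofuran-6(2H)-one, via C5 epimer 17 (not isolated)
Conditions: [(Ph3P)CuH]6 (0.4 equiv), PhMe, H2O (3 equiv), rt; then DBU (0.3 equiv), rt
Reagents that add atoms: none
Why: In this Stryker conjugate reduction the copper hydride should add only at C4, the unsubstituted β-carbon of the α-methoxy enone (C7=C7a is a donor-deactivated, fully β-substituted vinylogous ester and the allyl group is unactivated), and DBU should then equilibrate C5 through the enolate to the epimer with the methoxy group pseudo-equatorial and trans to the pseudo-axial 3a-allyl group.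

**Compound list**

1 | (5S)-5-methyldihydrofuran-2(3H)-one [(S)-γ-valerolactone] | C[C@@H]1OC(=O)CC1 | starting material
2 | (5S)-5-methyl-3-(phenylselanyl)dihydrofuran-2(3H)-one (both C3 epimers; not isolated) | C[C@@H]1OC(=O)C([Se]c2ccccc2)C1 | intermediate
3 | (5S)-5-methylfuran-2(5H)-one | C[C@@H]1OC(=O)C=C1 | intermediate
4 | (3,4,5-trimethoxyphenyl)magnesium bromide | COc1cc([Mg]Br)cc(OC)c1OC | starting material
5 | trimethyl{[(4S,5S)-5-methyl-4-(3,4,5-trimethoxyphenyl)-4,5-dihydrofuran-2-yl]oxy}silane (not isolated) | C[C@@H]1OC(O[Si](C)(C)C)=C[C@H]1c1cc(OC)c(OC)c(OC)c1 | intermediate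
6 | (4S,5S)-5-methyl-4-(3,4,5-trimethoxyphenyl)dihydrofuran-2(3H)-one | C[C@@H]1OC(=O)C[C@H]1c1cc(OC)c(OC)c(OC)c1 | intermediate
7 | allyl bromide (3-bromoprop-1-ene) | C=CCBr | starting material
8 | (3R,4S,5S)-5-methyl-3-(prop-2-en-1-yl)-4-(3,4,5-trimethoxyphenyl)dihydrofuran-2(3H)-one | C=CC[C@H]1C(=O)O[C@@H](C)[C@@H]1c2cc(OC)c(OC)c(OC)c2 | intermediate
9 | trimethyl orthoformate | COC(OC)OC | starting material
10 | trimethyl{[(4R,5S)-5-methyl-3-(prop-2-en-1-yl)-4-(3,4,5-trimethoxyphenyl)-4,5-dihydrofuran-2-yl]oxy}silane (not isolated) | C=CCC1=C(O[Si](C)(C)C)O[C@@H](C)[C@@H]1c2cc(OC)c(OC)c(OC)c2 | intermediate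
11 | (3S,4R,5S)-3-(dimethoxymethyl)-5-methyl-3-(prop-2-en-1-yl)-4-(3,4,5-trimethoxyphenyl)dihydrofuran-2(3H)-one | C=CC[C@]1(C(OC)OC)C(=O)O[C@@H](C)[C@@H]1c2cc(OC)c(OC)c(OC)c2 | intermediate
12 | 1-methoxypropan-2-one (methoxyacetone) | COCC(C)=O | starting material
13 | (Z)-1-methoxy-2-(trimethylsilyloxy)prop-1-ene | CO/C=C(/C)O[Si](C)(C)C | intermediate
14 | (3S,4R,5S)-3-(1,2-dimethoxy-3-oxobutyl)-5-methyl-3-(prop-2-en-1-yl)-4-(3,4,5-trimethoxyphenyl)dihydrofuran-2(3H)-one (side-chain diastereomers; not isolated) | C=CC[C@]1(C(OC)C(OC)C(C)=O)C(=O)O[C@@H](C)[C@@H]1c2cc(OC)c(OC)c(OC)c2 | intermediate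
15 | (4S)-4-[(1R,2S)-2-hydroxy-1-(3,4,5-trimethoxyphenyl)propyl]-5,6-dimethoxy-4-(prop-2-en-1-yl)cyclohexane-1,3-dione (C5/C6 epimers; present as its dilithium salt; not isolated) | C=CC[C@@]1(C(OC)C(OC)C(=O)CC1=O)[C@@H](c2cc(OC)c(OC)c(OC)c2)[C@H](C)O | intermediate
16 | (2S,3R,3aS)-5-methoxy-2-methyl-3a-(prop-2-en-1-yl)-3-(3,4,5-trimethoxyphenyl)-3,3a-dihydro-1-benzofuran-6(2H)-one | C=CC[C@]12C=C(OC)C(=O)C=C1O[C@@H](C)[C@@H]2c1cc(OC)c(OC)c(OC)c1 | intermediate
17 | (2S,3R,3aR,5S)-5-methoxy-2-methyl-3a-(prop-2-en-1-yl)-3-(3,4,5-trimethoxyphenyl)-3,3a,4,5-tetrahydro-1-benzofuran-6(2H)-one (not isolated) | C=CC[C@]12C[C@H](OC)C(=O)C=C1O[C@@H](C)[C@@H]2c1cc(OC)c(OC)c(OC)c1 | intermediate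
18 | (2S,3R,3aR,5R)-5-methoxy-2-methyl-3a-(prop-2-en-1-yl)-3-(3,4,5-trimethoxyphenyl)-3,3a,4,5-tetrahydro-1-benzofuran-6(2H)-one | C=CC[C@]12C[C@@H](OC)C(=O)C=C1O[C@@H](C)[C@@H]2c1cc(OC)c(OC)c(OC)c1 | target

Total steps: 7 (including the one-step preparation of 13). Longest linear sequence: 6 steps (1 → 3 → 6 → 8 → 11 → 16 → 18).

**Steps most likely to fail**

Step 6. What may go wrong: slow or misdirected capture of the congested oxocarbenium ion at C4 (hydrolysis of the enol silane, Prins or Friedel–Crafts capture), loss of methanol before the ring is closed (an open enone of the wrong geometry cannot cyclise), or reluctant acylation at the hindered lactone carbonyl. The fallback changes the bond set and makes C3a–C4 instead of C4–C5. It sets out from 8 and comes back to the route at 18. Ketene silyl acetal 10, made from 8 as in step 4, would undergo a Mukaiyama–Michael addition to purchased 3-methoxybut-3-en-2-one (catalytic Me3SiOTf, CH2Cl2, −78 °C, acidic work-up), anti to the aryl group. This should give the keto lactone (3R,4R,5S)-3-(2-methoxy-3-oxobutyl)-5-methyl-3-(prop-2-en-1-yl)-4-(3,4,5-trimethoxyphenyl)dihydrofuran-2(3H)-one F1. LiN(SiMe3)2 followed by TsOH (Dieckmann closure, cyclodehydration, C5 equilibrating) would then give 18 directly, without the dienone 16 and without step 7.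

Step 7. What may go wrong: hydride delivery at the wrong site (1,2-reduction at C6, attack on the vinylogous ester, hydrometalation of the allyl group), or slow or poorly biased equilibration at C5. The fallback takes the reduction out of the bicyclic dienone and places it before ring closure. It sets out from 11 (with 13) and comes back to the route at 18. Only the first stage of step 6 is run and methoxy ketone 14 is isolated. DBU then removes methanol to give the open-chain enone (3S,4R,5S)-3-(2-methoxy-3-oxobut-1-en-1-yl)-5-methyl-3-(prop-2-en-1-yl)-4-(3,4,5-trimethoxyphenyl)dihydrofuran-2(3H)-one F2, either geometry being usable. Its conjugate reduction with the same copper hydride, now with a single conjugated C=C and no competing vinylogous ester, should give the keto lactone F1 described above. LiN(SiMe3)2 followed by TsOH would close it to 18.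

Step 4. What may go wrong: low conversion of the tetrasubstituted ketene acetal towards the dimethoxycarbenium ion (protodesilylation back to 8) or eroded facial selectivity. The fallback installs C4 by an aldol reaction and adjusts the oxidation level afterwards. It sets out from 8 and comes back to the route at 11. The lithium enolate of 8 would be treated with monomeric formaldehyde (from cracked paraformaldehyde, −78 °C), which should add anti to the aryl group to give (3S,4R,5S)-3-(hydroxymethyl)-5-methyl-3-(prop-2-en-1-yl)-4-(3,4,5-trimethoxyphenyl)dihydrofuran-2(3H)-one F3. Dess–Martin oxidation would give (3S,4R,5S)-5-methyl-2-oxo-3-(prop-2-en-1-yl)-4-(3,4,5-trimethoxyphenyl)oxolane-3-carbaldehyde F4. Acetalisation (HC(OMe)3, catalytic TsOH, MeOH) would then return 11.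

Further compounds
F1 | step 6 | (3R,4R,5S)-3-(2-methoxy-3-oxobutyl)-5-methyl-3-(prop-2-en-1-yl)-4-(3,4,5-trimethoxyphenyl)dihydrofuran-2(3H)-one (side-chain epimers) | C=CC[C@]1(CC(OC)C(C)=O)C(=O)O[C@@H](C)[C@@H]1c2cc(OC)c(OC)c(OC)c2
F2 | step 7 | (3S,4R,5S)-3-(2-methoxy-3-oxobut-1-en-1-yl)-5-methyl-3-(prop-2-en-1-yl)-4-(3,4,5-trimethoxyphenyl)dihydrofuran-2(3H)-one | C=CC[C@]1(C=C(OC)C(C)=O)C(=O)O[C@@H](C)[C@@H]1c2cc(OC)c(OC)c(OC)c2
F3 | step 4 | (3S,4R,5S)-3-(hydroxymethyl)-5-methyl-3-(prop-2-en-1-yl)-4-(3,4,5-trimethoxyphenyl)dihydrofuran-2(3H)-one | C=CC[C@]1(CO)C(=O)O[C@@H](C)[C@@H]1c2cc(OC)c(OC)c(OC)c2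
F4 | step 4 | (3S,4R,5S)-5-methyl-2-oxo-3-(prop-2-en-1-yl)-4-(3,4,5-trimethoxyphenyl)oxolane-3-carbaldehyde | C=CC[C@]1(C=O)C(=O)O[C@@H](C)[C@@H]1c2cc(OC)c(OC)c(OC)c2
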